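**Retrosynthetic overview**

1. The two esters go on last (C9 tiglate, then C7 senecioate). The C1 ketone comes from allylic C–H oxidation of the C2=C3 alkene before the last ring is closed.
2. Key disconnection C9–C10: iron-hydride hydrogen-atom transfer to an exocyclic methylene on C10 gives a tertiary cyclobutyl radical that closes the seven-membered ring onto the C9 aldehyde. The same event creates the C10 methyl group, the quaternary centre and the C9 carbinol.
3. Enabling feature: in the cyclobutane C4–C5–C11–C10, the methylene-bearing C10 and the chain-bearing C5 (chain C6Me2–C7H(OSi)–C8H2–C9HO) are 1,3 across the four-membered ring, and the chain lies on the face anti to the enone bridge, so C9 is held directly under C10.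
4. The six-membered ring is made by a gold-catalysed silyl enol ether–alkyne cyclization that bridges the two α-carbons of a 3-substituted cyclobutanone. That ketone comes from a dichloroketene [2+2] cycloaddition on a reverse-prenylated homoallylic ether.
5. Ring order: cyclobutane (step 3), cyclohexene (step 8), cycloheptane (step 13). C7 is set by asymmetric reverse prenylation, C5/C11 by a chiral-amide desymmetrization; C4, C10 and C9 follow from these.

Key step: step 13

Remark: the skeleton is numbered as a longipinane (C1 ketone, C2=C3(CH3), C4, C5, C6(CH3)2, C7–O-senecioate, C8, C9–O-tiglate, C10–CH3, C11; cyclobutane = C4–C5–C11–C10), and these locants are also used for the corresponding atoms of the intermediates. The sense of induction in steps 1 and 5 is assumed from the usual models; the antipodal ligand or amine would be used if it proved opposite. TBS = tert-butyldimethylsilyl; CIP descriptors were assigned by hand, and the SMILES are authoritative.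

**Step 1**
Reactants: 1 3-(TBS-oxy)propan-1-ol; 2 3-methylbuta-1,2-diene
Product: 3 (3R)-1-(TBS-oxy)-4,4-dimethylhex-5-en-3-ol
Conditions: [Ir(cod)Cl]2 (2.5 mol %), SEGPHOS (5 mol %, enantiomer giving the 3R alcohol), 4-chloro-3-nitrobenzoic acid (10 mol %), Cs2CO3 (20 mol %), THF, 70 °C, sealed tube
Reagents that add atoms: none
Why: Iridium-catalysed transfer-hydrogenative carbonyl reverse prenylation from the alcohol oxidation level: the catalyst dehydrogenates 1 to the aldehyde and hydrometalates the allene to a 1,1-dimethylallyl iridium species that adds through its substituted terminus in a closed transition state, so the SEGPHOS ligand sets the C7 carbinol centre (R) while the C6 gem-dimethyl carbon and the vinyl group needed for step 3 arrive in the same operation.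

**Step 2**
Reactants: 3 (3R)-1-(TBS-oxy)-4,4-dimethylhex-5-en-3-ol
Product: 4 (4R)-4,6-bis(TBS-oxy)-3,3-dimethylhex-1-ene
Conditions: TBSOTf, 2,6-lutidine, CH2Cl2, −78 → 0 °C
Reagents that add atoms: tert-butyldimethylsilyl trifluoromethanesulfonate, CC(C)(C)[Si](C)(C)OS(=O)(=O)C(F)(F)F
Why: Silylation of the hindered secondary alcohol with a silyl triflate and a non-nucleophilic base should be clean and leaves the stereocentre untouched.

**Step 3**
Reactants: 4 (4R)-4,6-bis(TBS-oxy)-3,3-dimethylhex-1-ene; 5 trichloroacetyl chloride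
Product: 7 2,2-dichloro-3-[(3R)-3,5-bis(TBS-oxy)-2-methylpentan-2-yl]cyclobutan-1-one (both epimers at ring C3), via dichloroketene 6 (not isolated)
Conditions: Zn–Cu couple, POCl3, Et2O, sonication, 15–25 °C
Reagents that add atoms: none
Why: Thermal [2+2] cycloaddition of dichloroketene with the hindered monosubstituted alkene joins the ketene carbonyl carbon to the terminal CH2 and gives the 3-substituted 2,2-dichlorocyclobutanone; the new ring stereocentre forms unselectively but is no longer stereogenic after step 4.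

**Step 4**
Reactants: 7 2,2-dichloro-3-[(3R)-3,5-bis(TBS-oxy)-2-methylpentan-2-yl]cyclobutan-1-one
Product: 8 3-[(3R)-3,5-bis(TBS-oxy)-2-methylpentan-2-yl]cyclobutan-1-one
Conditions: Zn dust, NH4Cl, MeOH, rt
Reagents that add atoms: none
Why: Zinc reductive dechlorination of the α,α-dichloroketone gives the cyclobutanone whose two α-methylene groups are equivalent but for the remote C7 centre.

**Step 5**
Reactants: 8 3-[(3R)-3,5-bis(TBS-oxy)-2-methylpentan-2-yl]cyclobutan-1-one
Product: 10 trimethylsilyl enol ether {[(3S)-3-[(3R)-3,5-bis(TBS-oxy)-2-methylpentan-2-yl]cyclobut-1-en-1-yl]oxy}trimethylsilane, via lithium enolate 9 (not isolated)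
Conditions: (R,R)-bis(1-phenylethyl)amine, n-BuLi, THF, −78 °C; then TMSCl and 8 (in situ quench), −100 °C
Reagents that add atoms: chlorotrimethylsilane, C[Si](C)(C)Cl
Why: Enantioselective deprotonation (desymmetrization) by a chiral lithium amide with in situ silyl chloride trapping: the base selects one of the two α-methylene groups under reagent control, which fixes the configuration of ring carbon 3 (the future C5) and defines which α-carbon becomes C11.

**Step 6**
Reactants: 10 trimethylsilyl enol ether; 11 1-bromobut-2-yne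
Product: 13 (2R,3S)-2-(but-2-yn-1-yl)-3-[(3R)-3,5-bis(TBS-oxy)-2-methylpentan-2-yl]cyclobutan-1-one, via benzyltrimethylammonium enolate 12 (not isolated)
Conditions: anhydrous benzyltrimethylammonium fluoride (1.0 equiv), 11 (1.5 equiv, present from the start), 4 Å molecular sieves, THF, −40 → 0 °C
Reagents that add atoms: none
Why: Fluoride-mediated regiospecific alkylation of a silyl enol ether: the stoichiometric fluoride cleaves the O–SiMe3 bond far faster than the two TBS ethers and releases the regiodefined quaternary ammonium enolate in the presence of the propargylic bromide, so SN2 alkylation should outrun proton exchange and occur on the face trans to the bulky tert-alkyl substituent, setting the future C11 (2R).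

**Step 7**
Reactants: 13 (2R,3S)-2-(but-2-yn-1-yl)-3-[(3R)-3,5-bis(TBS-oxy)-2-methylpentan-2-yl]cyclobutan-1-one
Product: 15 TBS enol ether of 13 (C=C towards the unsubstituted α-carbon), via kinetic lithium enolate 14 (not isolated)
Conditions: lithium diisopropylamide (1.1 equiv), THF, −78 °C; then TBSCl, DMPU, −78 → 0 °C
Reagents that add atoms: tert-butyl(chloro)dimethylsilane, CC(C)(C)[Si](C)(C)Cl
Why: Kinetic deprotonation by the hindered amide at the unsubstituted α'-methylene rather than the substituted α-methine, followed by O-silylation, gives the regiodefined silyl enol ether without touching a stereocentre.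

**Step 8**
Reactants: 15 TBS enol ether of 13
Product: 16 (1R,5R,7R)-7-[(3R)-3,5-bis(TBS-oxy)-2-methylpentan-2-yl]-2-methylbicyclo[3.1.1]hept-2-en-6-one (side chain anti to the ene bridge)
Conditions: (2-biphenylyl)di-tert-butylphosphine gold acetonitrile hexafluoroantimonate, [(JohnPhos)Au(NCMe)]SbF6 (5 mol %), CH2Cl2–MeOH 10:1, rt
Reagents that add atoms: none
Why: Gold-catalysed 6-endo-dig carbocyclization of a silyl enol ether onto a tethered alkyne (Conia-ene type): the enol carbon (future C4) attacks the activated alkyne carbon that bears the methyl group, protodeauration by methanol leaves the C2=C3 alkene with its C3 methyl, and since the tether on C11 can reach only its own face the new C4 centre is fixed and the bridge forms anti to the C5 side chain.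

**Step 9**
Reactants: 16 bicyclic cyclobutanone
Product: 17 7-[(3R)-3,5-bis(TBS-oxy)-2-methylpentan-2-yl]-2-methyl-6-methylidenebicyclo[3.1.1]hept-2-ene (ring configuration as in 16)
Conditions: Ph3PCH3Br, KOtBu, toluene, 0 → 80 °C
Reagents that add atoms: methyltriphenylphosphonium bromide, C[P+](c1ccccc1)(c1ccccc1)c1ccccc1.[Br-]
Why: Wittig methylenation of the strained, non-enolisable cyclobutanone installs on C10 the exocyclic alkene that will become both the methyl group and the radical centre.

**Step 10**
Reactants: 17 methylidene diene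
Product: 18 7-[(3R)-3,5-bis(TBS-oxy)-2-methylpentan-2-yl]-4-methyl-6-methylidenebicyclo[3.1.1]hept-3-en-2-one (ring configuration as in 16)
Conditions: dirhodium tetrakis(caprolactamate) Rh2(cap)4 (1 mol %), t-BuOOH (70 % aq., 5 equiv), K2CO3 (0.5 equiv), CH2Cl2, rt
Reagents that add atoms: tert-butyl hydroperoxide, CC(C)(C)OO
Why: Dirhodium-catalysed allylic C–H oxidation with tert-butyl hydroperoxide should attack the secondary allylic methylene C1 next to the unsubstituted alkene carbon (the α-pinene-to-verbenone preference), because the bridgehead allylic C–H bonds cannot conjugate in the derived radical and the exocyclic alkene has no other allylic hydrogen.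

**Step 11**
Reactants: 18 methylidene enone
Product: 19 7-[(3R)-3-(TBS-oxy)-5-hydroxy-2-methylpentan-2-yl]-4-methyl-6-methylidenebicyclo[3.1.1]hept-3-en-2-one
Conditions: HF·pyridine, pyridine, THF, 0 °C
Reagents that add atoms: none
Why: Buffered fluoride cleaves the unhindered primary silyl ether much faster than the secondary silyl ether flanked by the quaternary carbon.

**Step 12**
Reactants: 19 primary alcohol
Product: 20 (3R)-3-(TBS-oxy)-4-methyl-4-[4-methyl-6-methylidene-2-oxobicyclo[3.1.1]hept-3-en-7-yl]pentanal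
Conditions: Dess–Martin periodinane (1.3 equiv), CH2Cl2, 0 °C → rt
Reagents that add atoms: none
Why: Dess–Martin oxidation gives the β-silyloxy aldehyde under non-basic conditions that avoid elimination.

**Step 13**
Reactants: 20 aldehyde carrying the exocyclic methylene
Product: 21 (4R,5S,7R,9R,10R,11R)-9-hydroxy-7-(TBS-oxy)longipin-2-en-1-one
Conditions: Fe(acac)3 (30 mol %), PhSiH3 (2.5 equiv, slow addition), EtOH (0.02 M), 60 °C
Reagents that add atoms: none
Why: An iron hydride formed from Fe(acac)3, phenylsilane and ethanol transfers a hydrogen atom to the terminal carbon of the exocyclic alkene (Markovnikov sense), which creates the C10 methyl group and a tertiary cyclobutyl radical at C10; this radical adds to the aldehyde carbon C9, and the alkoxy radical is reduced by the divalent iron and protonated. The closest known reaction type is the iron-hydride-initiated reductive radical coupling of unactivated alkenes with ketones (intramolecular) and aldehydes. The seven-membered ring closes in the 7-exo-trig mode onto C=O, as a four-carbon bridge across the 1,3-positions of the cyclobutane. At C10 the chain anchored on C5 can reach only the face of the planar radical anti to the enone bridge, so the new bond is anti and the methyl ends up syn, the only geometry the tricycle allows. At C9 the twist-chair transition state with the C7 silyloxy group pseudo-equatorial should turn the aldehyde oxygen away from the C10 methyl group, which gives the 7,9-trans relationship. The step needs hydrogen-atom transfer to the electron-rich, strained 1,1-disubstituted alkene rather than to the electron-poor enone (secured by installing the ketone first), and ring closure faster than reduction or ring opening of the radical (secured by the rigid 1,3-cis arrangement, the C6 gem-dimethyl group, and β C–C bonds that lie orthogonal to the radical orbital).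

**Step 14**
Reactants: 21 tricyclic hydroxy enone; 22 (E)-2-methylbut-2-enoyl chloride
Product: 23 (4R,5S,7R,9R,10R,11R)-7-(TBS-oxy)-9-[(E)-2-methylbut-2-enoyloxy]longipin-2-en-1-one
Conditions: pyridine, DMAP (0.2 equiv), CH2Cl2, 0 → 40 °C
Reagents that add atoms: none
Why: DMAP-catalysed acylation of the C9 alcohol with the acid chloride; the E geometry of the tiglate is the thermodynamic one and should be retained.

**Step 15**
Reactants: 23 tiglate silyl ether
Product: 24 (4R,5S,7R,9R,10R,11R)-7-hydroxy-9-[(E)-2-methylbut-2-enoyloxy]longipin-2-en-1-one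
Conditions: HF·pyridine, THF, 0 °C → rt
Reagents that add atoms: none
Why: Acidic fluoride desilylation frees the C7 alcohol without the base-promoted acyl migration from O9 or ester isomerization that a basic fluoride source could cause.

**Step 16**
Reactants: 24 hydroxy tiglate; 25 3-methylbut-2-enoic acid
Product: 27 CNP0277258.1 (4R,5S,7R,9R,10R,11R)-7-(3-methylbut-2-enoyloxy)-9-[(E)-2-methylbut-2-enoyloxy]longipin-2-en-1-one, via mixed anhydride 26 (not isolated)
Conditions: 25, 2,4,6-trichlorobenzoyl chloride, Et3N, THF, rt; then 24, DMAP, toluene, rt → 50 °C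
Reagents that add atoms: none
Why: Yamaguchi esterification: the mixed anhydride acylates the hindered C7 alcohol under DMAP activation and avoids the acid chloride plus amine base combination that would deconjugate the senecioyl group through its vinylketene.

**Compound list**

1 | 3-(TBS-oxy)propan-1-ol | CC(C)(C)[Si](C)(C)OCCCO | starting material
2 | 3-methylbuta-1,2-diene | CC(C)=C=C | starting material
3 | (3R)-1-(TBS-oxy)-4,4-dimethylhex-5-en-3-ol | CC(C)(C)[Si](C)(C)OCC[C@@H](O)C(C)(C)C=C | intermediate
4 | (4R)-4,6-bis(TBS-oxy)-3,3-dimethylhex-1-ene | CC(C)(C)[Si](C)(C)OCC[C@@H](O[Si](C)(C)C(C)(C)C)C(C)(C)C=C | intermediate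
5 | trichloroacetyl chloride | ClC(=O)C(Cl)(Cl)Cl | starting material
6 | dichloroketene | ClC(Cl)=C=O | intermediate
7 | 2,2-dichloro-3-[(3R)-3,5-bis(TBS-oxy)-2-methylpentan-2-yl]cyclobutan-1-one (epimers at ring C3) | CC(C)(C)[Si](C)(C)OCC[C@@H](O[Si](C)(C)C(C)(C)C)C(C)(C)C1CC(=O)C1(Cl)Cl | intermediate
8 | 3-[(3R)-3,5-bis(TBS-oxy)-2-methylpentan-2-yl]cyclobutan-1-one | CC(C)(C)[Si](C)(C)OCC[C@@H](O[Si](C)(C)C(C)(C)C)C(C)(C)C1CC(=O)C1 | intermediate
9 | lithium (3S)-3-[(3R)-3,5-bis(TBS-oxy)-2-methylpentan-2-yl]cyclobut-1-en-1-olate | [Li+].CC(C)(C)[Si](C)(C)OCC[C@@H](O[Si](C)(C)C(C)(C)C)C(C)(C)[C@H]1CC([O-])=C1 | intermediate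
10 | {[(3S)-3-[(3R)-3,5-bis(TBS-oxy)-2-methylpentan-2-yl]cyclobut-1-en-1-yl]oxy}trimethylsilane | CC(C)(C)[Si](C)(C)OCC[C@@H](O[Si](C)(C)C(C)(C)C)C(C)(C)[C@H]1CC(O[Si](C)(C)C)=C1 | intermediate
11 | 1-bromobut-2-yne | CC#CCBr | starting material
12 | benzyltrimethylammonium (3S)-3-[(3R)-3,5-bis(TBS-oxy)-2-methylpentan-2-yl]cyclobut-1-en-1-olate | C[N+](C)(C)Cc1ccccc1.CC(C)(C)[Si](C)(C)OCC[C@@H](O[Si](C)(C)C(C)(C)C)C(C)(C)[C@H]1CC([O-])=C1 | intermediate
13 | (2R,3S)-2-(but-2-yn-1-yl)-3-[(3R)-3,5-bis(TBS-oxy)-2-methylpentan-2-yl]cyclobutan-1-one | CC(C)(C)[Si](C)(C)OCC[C@@H](O[Si](C)(C)C(C)(C)C)C(C)(C)[C@H]1CC(=O)[C@@H]1CC#CC | intermediate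
14 | kinetic lithium enolate of 13 (C=C towards the unsubstituted α-carbon) | [Li+].CC(C)(C)[Si](C)(C)OCC[C@@H](O[Si](C)(C)C(C)(C)C)C(C)(C)[C@H]1C=C([O-])[C@@H]1CC#CC | intermediate
15 | TBS enol ether of 13 (C=C towards the unsubstituted α-carbon) | CC(C)(C)[Si](C)(C)OCC[C@@H](O[Si](C)(C)C(C)(C)C)C(C)(C)[C@H]1C=C(O[Si](C)(C)C(C)(C)C)[C@@H]1CC#CC | intermediate
16 | (1R,5R,7R)-7-[(3R)-3,5-bis(TBS-oxy)-2-methylpentan-2-yl]-2-methylbicyclo[3.1.1]hept-2-en-6-one | CC(C)(C)[Si](C)(C)OCC[C@@H](O[Si](C)(C)C(C)(C)C)C(C)(C)[C@@H]1[C@H]2CC=C(C)[C@@H]1C2=O | intermediate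
17 | 7-[(3R)-3,5-bis(TBS-oxy)-2-methylpentan-2-yl]-2-methyl-6-methylidenebicyclo[3.1.1]hept-2-ene | CC(C)(C)[Si](C)(C)OCC[C@@H](O[Si](C)(C)C(C)(C)C)C(C)(C)[C@@H]1[C@H]2CC=C(C)[C@@H]1C2=C | intermediate
18 | 7-[(3R)-3,5-bis(TBS-oxy)-2-methylpentan-2-yl]-4-methyl-6-methylidenebicyclo[3.1.1]hept-3-en-2-one | CC(C)(C)[Si](C)(C)OCC[C@@H](O[Si](C)(C)C(C)(C)C)C(C)(C)[C@@H]1[C@H]2C(=O)C=C(C)[C@@H]1C2=C | intermediate
19 | 7-[(3R)-3-(TBS-oxy)-5-hydroxy-2-methylpentan-2-yl]-4-methyl-6-methylidenebicyclo[3.1.1]hept-3-en-2-one | OCC[C@@H](O[Si](C)(C)C(C)(C)C)C(C)(C)[C@@H]1[C@H]2C(=O)C=C(C)[C@@H]1C2=C | intermediate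
20 | (3R)-3-(TBS-oxy)-4-methyl-4-[4-methyl-6-methylidene-2-oxobicyclo[3.1.1]hept-3-en-7-yl]pentanal | O=CC[C@@H](O[Si](C)(C)C(C)(C)C)C(C)(C)[C@@H]1[C@H]2C(=O)C=C(C)[C@@H]1C2=C | intermediate
21 | (4R,5S,7R,9R,10R,11R)-9-hydroxy-7-(TBS-oxy)longipin-2-en-1-one | O[C@@H]1C[C@@H](O[Si](C)(C)C(C)(C)C)C(C)(C)[C@@H]2[C@H]3C(=O)C=C(C)[C@@H]2[C@]31C | intermediate
22 | (E)-2-methylbut-2-enoyl chloride (tigloyl chloride) | C/C=C(\C)C(Cl)=O | starting material
23 | (4R,5S,7R,9R,10R,11R)-7-(TBS-oxy)-9-[(E)-2-methylbut-2-enoyloxy]longipin-2-en-1-one | C/C=C(\C)C(=O)O[C@@H]1C[C@@H](O[Si](C)(C)C(C)(C)C)C(C)(C)[C@@H]2[C@H]3C(=O)C=C(C)[C@@H]2[C@]31C | intermediate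
24 | (4R,5S,7R,9R,10R,11R)-7-hydroxy-9-[(E)-2-methylbut-2-enoyloxy]longipin-2-en-1-one | C/C=C(\C)C(=O)O[C@@H]1C[C@@H](O)C(C)(C)[C@@H]2[C@H]3C(=O)C=C(C)[C@@H]2[C@]31C | intermediate
25 | 3-methylbut-2-enoic acid | CC(C)=CC(=O)O | starting material
26 | 3-methylbut-2-enoic 2,4,6-trichlorobenzoic anhydride | CC(C)=CC(=O)OC(=O)c1c(Cl)cc(Cl)cc1Cl | intermediate
27 | CNP0277258.1, (4R,5S,7R,9R,10R,11R)-7-(3-methylbut-2-enoyloxy)-9-[(E)-2-methylbut-2-enoyloxy]longipin-2-en-1-one | C/C=C(\C)C(=O)O[C@@H]1C[C@@H](OC(=O)C=C(C)C)C(C)(C)[C@@H]2[C@H]3C(=O)C=C(C)[C@@H]2[C@]31C | target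

**Total step count:** 16. **Longest linear sequence:** 16 steps (from 1).

**Steps most likely to fail**

Step 13. The tertiary cyclobutyl radical may be reduced by a second hydrogen-atom transfer before it closes the seven-membered ring, the addition to the aldehyde may revert through β-scission of the alkoxy radical, or facial selectivity at C9 may be poor. The fallback inverts the polarity of the radical closure and sets out from 16. Peterson olefination with lithiated (phenylsulfonylmethyl)trimethylsilane (THF, −78 °C → rt) should give the vinyl sulfone F1. Selective cleavage of the primary silyl ether (HF·pyridine, pyridine) would give the alcohol F2, and Dess–Martin oxidation the aldehyde F3. Samarium diiodide (SmI2, THF, HMPA, t-BuOH, −78 °C) then forms the ketyl at C9, which adds to the sulfone-activated exocyclic alkene in a ketyl–olefin cyclization to give the hydroxy sulfone F4. Sodium amalgam Na(Hg) with Na2HPO4 in MeOH removes the sulfonyl group and reveals the C10 methyl in the 1-deoxo alcohol F5. Acylation with 22 (pyridine, DMAP) gives the tiglate F6, and allylic oxidation with Rh2(cap)4 and t-BuOOH returns to the route at 23.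

Step 8. The strained siloxycyclobutene may be protodesilylated or ring-opened by the cationic gold catalyst, or the 5-exo-dig mode may compete. The fallback replaces the cycloisomerization by a cross-coupling and sets out from 10. Benzyltrimethylammonium fluoride releases the ammonium enolate 12 as in step 6, and this is alkylated with the known reagent (Z)-1-bromo-3-iodobut-2-ene (BrC/C=C(/C)I) to give the iodoalkenyl ketone F7. Intramolecular α-alkenylation of the ketone by zerovalent palladium (Pd(PPh3)4, PhOK, THF, 65 °C) then closes the C3–C4 bond and returns to the route at 16.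

Step 5. The chiral amide may discriminate poorly between the two α-methylene groups, or the enolate may equilibrate, so that the C5/C11 configuration is set with low selectivity. The fallback uses an auxiliary and sets out from 8. Condensation with (S)-1-amino-2-(methoxymethyl)pyrrolidine (SAMP) gives the hydrazone F8. Deprotonation with lithium diisopropylamide and alkylation with 11 gives the alkylated hydrazone F9, in which the auxiliary fixes the configuration of the alkylated carbon and the trans preference of the ring substituent selects the α-carbon. The cis isomer from the other aza-enolate is removed by chromatography. Cleavage with aqueous oxalic acid in Et2O returns to the route at 13.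

**Further compounds**

F1 | step 13 | 7-[(3R)-3,5-bis(TBS-oxy)-2-methylpentan-2-yl]-2-methyl-6-(phenylsulfonylmethylidene)bicyclo[3.1.1]hept-2-ene | CC(C)(C)[Si](C)(C)OCC[C@@H](O[Si](C)(C)C(C)(C)C)C(C)(C)[C@@H]1[C@H]2CC=C(C)[C@@H]1C2=CS(=O)(=O)c1ccccc1
F2 | step 13 | primary alcohol from F1 | OCC[C@@H](O[Si](C)(C)C(C)(C)C)C(C)(C)[C@@H]1[C@H]2CC=C(C)[C@@H]1C2=CS(=O)(=O)c1ccccc1
F3 | step 13 | aldehyde from F2 | O=CC[C@@H](O[Si](C)(C)C(C)(C)C)C(C)(C)[C@@H]1[C@H]2CC=C(C)[C@@H]1C2=CS(=O)(=O)c1ccccc1
F4 | step 13 | 9-hydroxy-7-(TBS-oxy)longipin-2-ene carrying CH2SO2Ph in place of the C10 methyl | O[C@@H]1C[C@@H](O[Si](C)(C)C(C)(C)C)C(C)(C)[C@@H]2[C@H]3CC=C(C)[C@@H]2[C@]31CS(=O)(=O)c1ccccc1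
F5 | step 13 | 9-hydroxy-7-(TBS-oxy)longipin-2-ene | O[C@@H]1C[C@@H](O[Si](C)(C)C(C)(C)C)C(C)(C)[C@@H]2[C@H]3CC=C(C)[C@@H]2[C@]31C
F6 | step 13 | 7-(TBS-oxy)-9-[(E)-2-methylbut-2-enoyloxy]longipin-2-ene | C/C=C(\C)C(=O)O[C@@H]1C[C@@H](O[Si](C)(C)C(C)(C)C)C(C)(C)[C@@H]2[C@H]3CC=C(C)[C@@H]2[C@]31C
F7 | step 8 | (2R,3S)-2-[(Z)-3-iodobut-2-en-1-yl]-3-[(3R)-3,5-bis(TBS-oxy)-2-methylpentan-2-yl]cyclobutan-1-one | CC(C)(C)[Si](C)(C)OCC[C@@H](O[Si](C)(C)C(C)(C)C)C(C)(C)[C@H]1CC(=O)[C@@H]1C/C=C(/C)I
F8 | step 5 | SAMP hydrazone of 8 | CC(C)(C)[Si](C)(C)OCC[C@@H](O[Si](C)(C)C(C)(C)C)C(C)(C)C1CC(=NN2CCC[C@H]2COC)C1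
F9 | step 5 | SAMP hydrazone of 13 | CC(C)(C)[Si](C)(C)OCC[C@@H](O[Si](C)(C)C(C)(C)C)C(C)(C)[C@H]1CC(=NN2CCC[C@H]2COC)[C@@H]1CC#CC
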